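## Structural features

The target is an ester of two unbranched pieces: a saturated pentacosanoyl chain (24 sp3 carbons plus the carbonyl carbon) and a 2-(4-hydroxyphenyl)ethyl unit acylated on its primary aliphatic oxygen. The alcohol part contains a single 1,4-disubstituted benzene ring, with a free phenolic hydroxyl on one carbon and the O–CH2–CH2 tether on the carbon para to it. There is no stereocentre and no ring besides the arene, so no stereochemical relationship has to be controlled. The fragile functions are the ester, which hydroxide, alkoxide or a phenoxide would cleave or transesterify, and the electron-rich phenol, which is easily oxidised, competes as an acyl acceptor and is alkylated by carbocations at the positions ortho to oxygen. The real difficulty is therefore selectivity, not the skeleton: the acyl group must sit only on the aliphatic oxygen, and that oxygen must be on the terminal, not the benzylic, carbon of the tether. The waxy, poorly soluble chain also narrows the choice of solvents and makes separation from lipophilic by-products laborious. The key step uses the fact that the O–CH2 carbon lies β to an arene carrying a para oxygen: the aryl–CH2–CH2–O unit is the adduct of an oxygen nucleophile with the terminal carbon of a 4-alkoxystyrene, whose radical cation is attacked at exactly that carbon.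

## Logic of the disconnections

**4 ⇒ 3.** The phenolic O–H of 4 is replaced by an O–C(CH3)3 bond; in the forward direction this aryl O–alkyl bond is the one cut. A free phenol cannot go through the oxidative step that precedes it: it would be oxidised by the excited photocatalyst, its O–H would compete as nucleophile and hydrogen donor, and the unprotected vinyl arene polymerises readily. The gain is that the arene partner becomes the stable, purchasable 2, whose alkoxy group still donates strongly enough to make the alkene easy to oxidise. An aryl acetate would raise the oxidation potential and leave two esters to be told apart at the end. The demand on the forward step is that acidolysis must leave the primary alkyl ester alone and must not let the departing tert-butyl cation alkylate the freed phenol ring, so a hydride-donating cation scavenger is included.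

**3 ⇒ 1 + 2.** The bond cut is the O–CH2 bond between the ester oxygen and the terminal tether carbon, together with the new benzylic C–H. This is where a carboxylate adds to the radical cation of the matching vinyl arene, so 3 falls into two catalogue compounds with no activating group, no leaving group and complete atom economy. The forward step must give anti-Markovnikov regiochemistry, must trap the radical cation with the carboxylate of 1 faster than with neutral 2, and must deliver hydrogen to the benzylic radical before it adds to more alkene. The design answers these with a catalytic base to supply carboxylate, a thiol as fast hydrogen donor, removal of the phenolic stabiliser from 2, and slow feeding of 2.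

## Other disconnections considered

**Alternative 1:** The cut runs through the arene itself, at the C4–C5 and C2–C3 bonds of a cyclohexenone forerunner of the phenol.
- Forward step: the enamine of 4-oxobutyl pentacosanoate A1 with a secondary amine catalyst would add to methyl vinyl ketone A2. The keto aldehyde would close by intramolecular aldol condensation to racemic 2-(4-oxocyclohex-2-en-1-yl)ethyl pentacosanoate A3. Dehydrogenation of A3, for example with Pd(OCOCF3)2 and O2 (aerobic dehydrogenation by divalent palladium), would give 4.
- In favour: the phenol appears only in the last step, so no protecting group is needed. The para relation of hydroxyl and side chain is fixed by the ring construction. Everything is thermal polar chemistry with no light source. On these three points the alternative equals or beats the chosen plan.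
- Against: it builds six ring carbons that come ready-made in 2. A1 is not a catalogue compound and would need two steps from 1 (monoacylation of a four-carbon diol, then oxidation). An aldehyde with two α-hydrogens is open to self-aldol reaction and double Michael addition. The stereocentre at the ring carbon bearing the side chain in A3 is made only to be destroyed. The aromatisation needs an oxidant at elevated temperature on a waxy substrate.
- Comparison: structurally, the chosen plan addresses the one bond that is actually hard, the O–CH2 bond. Mechanistically, the annulation is more familiar and easier to scale, but it makes two C–C bonds and a ring to reach what one C–O bond delivers. In step economy it needs about four steps from 1 against two.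

**Alternative 2:** The cut is the C8–C9 bond in the middle of the acyl chain.
- Forward step: 9-[2-(4-acetoxyphenyl)ethoxy]-9-oxononanoic acid A4 and an excess of stearic acid A5 would be co-electrolysed as partly neutralised salts at a Pt anode in methanol. Both carboxylates lose CO2 and the two primary radicals combine to give 2-(4-acetoxyphenyl)ethyl pentacosanoate A6. Selective removal of the aryl acetate would then give 4.
- In favour: it replaces 1, a costly odd-numbered very-long-chain acid, by cheap commodity acids, which is better than the chosen plan on raw-material cost. It needs no catalyst, and unbranched primary radicals are the most favourable case for Kolbe coupling.
- Against: the coupling is statistical, so both homocoupled products and disproportionation products accompany A6, all waxy and hard to separate. The arene sits in a cell run at high anode potential. The basic methanolic electrolyte can cleave the aryl acetate during the run. A4 needs at least two selective preparative steps. The final deacetylation must distinguish an aryl ester from an alkyl ester.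
- Comparison: structurally, it solves chain assembly, a problem that disappears when 1 is purchased, and leaves the phenol/alcohol differentiation to be solved twice. Mechanistically, both plans use radicals, but here two free radicals must meet without control, whereas carboxylate addition to a radical cation is regiodetermined. In step economy it needs at least four steps against two. The two plans are equal in needing one final phenol-unmasking step.

**Alternative 3:** The cut is the bond between the aromatic carbon and the benzylic CH2.
- Forward step: 2-bromoethyl pentacosanoate A7 and 1-(benzyloxy)-4-iodobenzene A8 would be joined by reductive cross-electrophile coupling with NiI2, a bipyridine ligand and Zn powder in an amide solvent. This would give 2-[4-(benzyloxy)phenyl]ethyl pentacosanoate A9, and hydrogenolysis (H2, Pd/C) would release 4.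
- In favour: the halogens dictate where the new bond forms, so there is no regiochemical question, which is equal to or better than the chosen plan. No polymerisable alkene is involved. Hydrogenolysis of a benzyl ether is neutral and generates no electrophile that could attack the phenol ring, which is better than acidolysis of a tert-butyl ether.
- Against: A7 must first be made from 1 by esterification with the bromo alcohol. An alkyl bromide with an acyloxy group on the neighbouring carbon is exposed to reductive β-elimination at zinc or at the alkylnickel stage, expelling the carboxylate of 1 and ethylene. This is the fragmentation used on purpose to remove 2-haloethyl esters. Homocoupling of either halide competes, and stoichiometric zinc and halide waste result.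
- Comparison: structurally, it forms a skeletal C–C bond where a C–O bond suffices, because the aryl–C2 unit is available intact in 2. Mechanistically, it is an organonickel radical process with a built-in fragmentation channel, against a redox-neutral, fully atom-economic addition. In step economy it needs three steps against two.

Key step: step 1

Remark: the structures are taken as consistent (acyl chain of 25 carbons including the carbonyl carbon, no stereocentre). Because both partners of the key step are purchasable and only one deprotection follows, the route has two steps, so the risk assessment at the end covers both of them and there are no further steps to rank.

## Route

Step 1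
Reactants: 1 pentacosanoic acid; 2 1-tert-butoxy-4-vinylbenzene (4-tert-butoxystyrene)
Product: 3 2-(4-tert-butoxyphenyl)ethyl pentacosanoate
Conditions: 9-mesityl-10-methylacridinium tetrafluoroborate (5 mol%), PhSH (20 mol%), 2,6-lutidine (25 mol%), 2 (1.5 equiv, filtered through basic Al2O3, added by syringe pump), degassed ClCH2CH2Cl (about 0.05 M in 1), 450 nm LEDs, 35–40 °C
Reagents that add atoms: none
Why: This is an acridinium-photoredox anti-Markovnikov hydroacyloxylation of a styrene, a known alkene radical-cation hydrofunctionalisation. Blue light excites the acridinium salt, whose excited state should be oxidising enough to take one electron from the vinyl arene of 2, the para tert-butoxy group lowering its oxidation potential. The carboxylate of 1, kept available by the catalytic 2,6-lutidine, adds to the terminal CH2 carbon of the radical cation because only this mode leaves the spin on the benzylic carbon, where the aryl ring stabilises it; this secures the required anti-Markovnikov O–CH2 bond, and no benzylic cation that could lead to the branched ester arises in the buffered medium. PhSH then transfers a hydrogen atom to the benzylic radical to give 3, and the PhS radical takes the electron back from the acridine radical, the thiolate being protonated by 1, so both catalytic cycles close and the process is redox-neutral. No ring is closed and no stereocentre is created, the new benzylic carbon being a CH2 group. Besides regiochemistry, the selectivity that matters is capture of the radical cation by carboxylate in preference to neutral 2 (cyclodimerisation or chain growth); both captures are expected to be fast, so the concentration ratio decides, and 2 is therefore freed of its phenolic stabiliser and fed slowly. The tert-butyl ether has no O–H that could add to the radical cation or quench the catalyst, and 1 has no oxidisable site, so both spectator parts should pass unchanged.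

Step 2
Reactants: 3 2-(4-tert-butoxyphenyl)ethyl pentacosanoate
Product: 4 2-(4-hydroxyphenyl)ethyl pentacosanoate
Conditions: CF3CO2H, Et3SiH (3 equiv), CH2Cl2, 0 °C to rt
Reagents that add atoms: none
Why: Acidolysis of an aryl tert-butyl ether, the same operation as the standard side-chain deprotection of tert-butyl-protected tyrosine: protonation of the ether oxygen and loss of the tert-butyl cation frees the phenol, while a primary alkyl ester is not cleaved by anhydrous CF3CO2H at room temperature. Et3SiH reduces the tert-butyl cation to isobutane by ionic hydride transfer, which should prevent Friedel–Crafts tert-butylation of the ring positions ortho to the new hydroxyl.

## Compound list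

1 | pentacosanoic acid | CCCCCCCCCCCCCCCCCCCCCCCCC(=O)O | starting material
2 | 1-tert-butoxy-4-vinylbenzene (4-tert-butoxystyrene) | C=Cc1ccc(OC(C)(C)C)cc1 | starting material
3 | 2-(4-tert-butoxyphenyl)ethyl pentacosanoate | CCCCCCCCCCCCCCCCCCCCCCCCC(=O)OCCc1ccc(OC(C)(C)C)cc1 | intermediate
4 | 2-(4-hydroxyphenyl)ethyl pentacosanoate | CCCCCCCCCCCCCCCCCCCCCCCCC(=O)OCCc1ccc(O)cc1 | target

## Step count and risk assessment

Total step count: 2. Longest linear sequence: 2 steps (1 → 3 → 4, with 2 entering in step 1).

Least certain steps:

**Step 1 (key step).** Three processes are the most likely to go wrong.
- Chain growth or cyclodimerisation of the terminal alkene radical cation with neutral 2 can outrun carboxylate capture, because a monosubstituted electron-rich styrene is a good partner for its own radical cation.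
- Part of the thiol co-catalyst can be consumed by thiol–ene addition to 2.
- The limited solubility of 1 in the chlorinated solvent keeps the carboxylate concentration low and slows capture further; gentle warming, dilution and, if needed, CHCl3 as co-solvent are the first adjustments.

Fallback for step 1: it sets out from 2 and 1 and returns to the route at 3. Hydroboration of 2 with 9-borabicyclo[3.3.1]nonane in THF followed by oxidation with NaOH/H2O2 should give the anti-Markovnikov alcohol 2-(4-tert-butoxyphenyl)ethan-1-ol F1. Steglich esterification of F1 with 1 (N,N'-dicyclohexylcarbodiimide, catalytic 4-(dimethylamino)pyridine, warm CH2Cl2) should then give 3. This replaces the photochemical radical-cation addition by two well-established polar steps, at the cost of one more operation and stoichiometric reagents.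

**Step 2.** The most likely fault is electrophilic tert-butylation of the liberated phenol ring, if hydride transfer from the silane does not keep pace with cation formation. Incomplete ether cleavage is the second possibility, if the waxy substrate is poorly dissolved at low temperature.

Fallback for step 2: it sets out from 1 and returns to the route at 4. 1 would be added, under the conditions of step 1, to the purchasable silyl-protected alkene tert-butyl(4-ethenylphenoxy)dimethylsilane F2 to give 2-[4-(tert-butyldimethylsilyloxy)phenyl]ethyl pentacosanoate F3. Bu4NF buffered with acetic acid in THF at 0 °C should then cleave the aryl silyl ether to 4. The unmasking becomes a fluoride-driven Si–O cleavage that generates no carbocation, and the buffer keeps the phenoxide from attacking the ester.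

## Further compounds

F1 | step 1 | 2-(4-tert-butoxyphenyl)ethan-1-ol | OCCc1ccc(OC(C)(C)C)cc1
F2 | step 2 | tert-butyl(4-ethenylphenoxy)dimethylsilane | C=Cc1ccc(O[Si](C)(C)C(C)(C)C)cc1
F3 | step 2 | 2-[4-(tert-butyldimethylsilyloxy)phenyl]ethyl pentacosanoate | CCCCCCCCCCCCCCCCCCCCCCCCC(=O)OCCc1ccc(O[Si](C)(C)C(C)(C)C)cc1
A1 | alternative 1 | 4-oxobutyl pentacosanoate | CCCCCCCCCCCCCCCCCCCCCCCCC(=O)OCCCC=O
A2 | alternative 1 | methyl vinyl ketone (but-3-en-2-one) | CC(=O)C=C
A3 | alternative 1 | 2-(4-oxocyclohex-2-en-1-yl)ethyl pentacosanoate (racemic) | CCCCCCCCCCCCCCCCCCCCCCCCC(=O)OCCC1C=CC(=O)CC1
A4 | alternative 2 | 9-[2-(4-acetoxyphenyl)ethoxy]-9-oxononanoic acid | CC(=O)Oc1ccc(CCOC(=O)CCCCCCCC(=O)O)cc1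
A5 | alternative 2 | stearic acid (octadecanoic acid) | CCCCCCCCCCCCCCCCCC(=O)O
A6 | alternative 2 | 2-(4-acetoxyphenyl)ethyl pentacosanoate | CCCCCCCCCCCCCCCCCCCCCCCCC(=O)OCCc1ccc(OC(C)=O)cc1
A7 | alternative 3 | 2-bromoethyl pentacosanoate | CCCCCCCCCCCCCCCCCCCCCCCCC(=O)OCCBr
A8 | alternative 3 | 1-(benzyloxy)-4-iodobenzene | Ic1ccc(OCc2ccccc2)cc1
A9 | alternative 3 | 2-[4-(benzyloxy)phenyl]ethyl pentacosanoate | CCCCCCCCCCCCCCCCCCCCCCCCC(=O)OCCc1ccc(OCc2ccccc2)cc1
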